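**Strategy.** The dihydropyran ring (O1, C2, C3, C4, C4a, C8a) is disconnected at O1–C2 by formally inserting a carbonyl carbon. This leads back to a seven-membered aryl lactone, a 3,3-dimethyl-1-benzoxepine-2,5-dione, made from the acylphloroglucinol and 2,2-dimethylsuccinic anhydride. In one operation a Lewis acid ionises the lactone, the tertiary acylium ion loses CO, and the cation at C2 (quaternary, between O1 and C3, 1,3 to the C4 carbonyl) is recaptured by the same oxygen O1. The ring thereby contracts to the 2,2-dimethylchroman-4-one. A tosylate on the neighbouring oxygen fixes which oxygen closes. Asymmetric transfer hydrogenation then sets C4 as R.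

Key step: step 4

Remark on the chemistry: the descriptor at C4 is read from the SMILES as R; primed locants (1′–6′) refer to the phloroglucinol ring of the dihydrochalcone, chroman locants (O1, C2–C4, C4a, C5–C8, C8a) to the target ring system.

Step 1
Reactants: 1 2-methylbenzene-1,3,5-triol (2-methylphloroglucinol); 2 3-phenylpropanoic acid
Product: 3 3-phenyl-1-(2,4,6-trihydroxy-3-methylphenyl)propan-1-one
Conditions: BF3·OEt2 (neat), 85 °C; aq. NaOAc work-up
Reagents that add atoms: none
Why: Friedel–Crafts (Nencki-type) C-acylation of the phloroglucinol by the acid–BF3 complex should occur at one of the two equivalent free ring carbons and stop after one acylation, because the chelated ketone deactivates the ring.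

Step 2
Reactants: 3 3-phenyl-1-(2,4,6-trihydroxy-3-methylphenyl)propan-1-one
Product: 4 3,5-dihydroxy-2-methyl-4-(3-phenylpropanoyl)phenyl 4-methylbenzenesulfonate
Conditions: TsCl (1.05 equiv), K2CO3, acetone, 0 °C to rt
Reagents that add atoms: 4-methylbenzenesulfonyl chloride (TsCl), Cc1ccc(cc1)S(Cl)(=O)=O
Why: Selective O-sulfonylation: only the 4′-OH (para to the ketone) is not hydrogen-bonded to the carbonyl and is the most acidic, so it alone should react, which blocks O-4′ for the later ring closures and gives a group that survives Lewis acids.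

Step 3
Reactants: 4 3,5-dihydroxy-2-methyl-4-(3-phenylpropanoyl)phenyl 4-methylbenzenesulfonate; 5 3,3-dimethyloxolane-2,5-dione (2,2-dimethylsuccinic anhydride)
Product: 7 8-hydroxy-3,3,7-trimethyl-2,5-dioxo-9-(3-phenylpropanoyl)-2,3,4,5-tetrahydro-1-benzoxepin-6-yl 4-methylbenzenesulfonate, via keto acid 6 (not isolated)
Conditions: AlCl3, PhNO2, 50 °C; aq. HCl; crude 6: EDC·HCl, DMAP (cat.), CH2Cl2 (5 mM), rt
Reagents that add atoms: none
Why: Friedel–Crafts acylation at C-5′, the only unsubstituted ring carbon, through the less hindered CH2–C=O carbonyl of the anhydride should give keto acid 6, whose hindered carboxyl group is then closed onto the adjacent 6′-OH by carbodiimide (Steglich) esterification in a 7-exo-trig acyl transfer helped by the gem-dimethyl group, O-4′ being blocked as the tosylate.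

Step 4
Reactants: 7 8-hydroxy-3,3,7-trimethyl-2,5-dioxo-9-(3-phenylpropanoyl)-2,3,4,5-tetrahydro-1-benzoxepin-6-yl 4-methylbenzenesulfonate
Product: 9 7-hydroxy-2,2,6-trimethyl-4-oxo-8-(3-phenylpropanoyl)-3,4-dihydro-2H-chromen-5-yl 4-methylbenzenesulfonate, via enone 8 (not isolated)
Conditions: AlCl3 (2.5 equiv), PhCl, 80 °C, N2 stream; cold 1 M HCl
Reagents that add atoms: none
Why: Proposed new method: AlCl3 binds the lactone carbonyl and ionises the aryl–acyl C–O bond as in a Fries rearrangement, giving an aluminium phenoxide and a tertiary acylium ion that, like the pivaloyl cation, should lose CO because no ring position is free for C-acylation (both ortho carbons and the para carbon of O1 are substituted). The resulting tertiary cation at C2 is either captured directly by the chelated phenoxide O1 or loses a proton to enone 8, which closes by acid-mediated 6-endo-trig oxa-Michael addition, so both channels give the six-membered ring; the closest known reactions are the decarbonylative tert-butylation seen in Friedel–Crafts reactions of pivaloyl chloride and the acid-mediated chromanone synthesis from phenols and 3-methylbut-2-enoic acid. No stereocentre is formed. The step needs closure onto O1 (O-6′) only, which the tosylate on the other ortho oxygen secures, and ionisation of the lactone in preference to the sulfonate and the two aryl ketones, which is expected because the hindered aryl ester is the only acyl–oxygen bond present. Loss of CO gas makes the contraction irreversible.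

Step 5
Reactants: 9 7-hydroxy-2,2,6-trimethyl-4-oxo-8-(3-phenylpropanoyl)-3,4-dihydro-2H-chromen-5-yl 4-methylbenzenesulfonate
Product: 10 (4R)-4,7-dihydroxy-2,2,6-trimethyl-8-(3-phenylpropanoyl)-3,4-dihydro-2H-chromen-5-yl 4-methylbenzenesulfonate
Conditions: RuCl[(R,R)-TsDPEN](p-cymene) (2 mol %), HCO2H/Et3N (5:2), DMF, 30 °C
Reagents that add atoms: none
Why: Noyori-type asymmetric transfer hydrogenation: the (R,R)-TsDPEN–Ru hydride should reduce the unchelated cyclic aryl ketone C4=O from the face that gives the (4R)-alcohol (CH–π contact between the η6-arene and the benzo ring, the sense known for 4-chromanone), while the 8-acyl ketone, flanked by two ortho substituents and chelated by 7-OH, should stay untouched.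

Step 6
Reactants: 10 (4R)-4,7-dihydroxy-2,2,6-trimethyl-8-(3-phenylpropanoyl)-3,4-dihydro-2H-chromen-5-yl 4-methylbenzenesulfonate
Product: 11 1-[(4R)-4,5,7-trihydroxy-2,2,6-trimethyl-3,4-dihydro-2H-chromen-8-yl]-3-phenylpropan-1-one
Conditions: LiOH (3 equiv), THF/H2O (3:1), 0 °C to rt; aq. NH4Cl
Reagents that add atoms: none
Why: Hydroxide attacks the sulfur of the aryl sulfonate (S–O cleavage; the phenoxide para to the 8-acyl group is a good leaving group), which should free 5-OH without touching the C4 carbinol, whose ring can no longer open by retro-oxa-Michael reaction.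

Compound list

1 | 2-methylbenzene-1,3,5-triol (2-methylphloroglucinol) | Cc1c(O)cc(O)cc1O | starting material
2 | 3-phenylpropanoic acid | OC(=O)CCc1ccccc1 | starting material
3 | 3-phenyl-1-(2,4,6-trihydroxy-3-methylphenyl)propan-1-one | Cc1c(O)cc(O)c(C(=O)CCc2ccccc2)c1O | intermediate
4 | 3,5-dihydroxy-2-methyl-4-(3-phenylpropanoyl)phenyl 4-methylbenzenesulfonate | Cc1c(OS(=O)(=O)c2ccc(C)cc2)cc(O)c(C(=O)CCc3ccccc3)c1O | intermediate
5 | 3,3-dimethyloxolane-2,5-dione (2,2-dimethylsuccinic anhydride) | CC1(C)CC(=O)OC1=O | starting material
6 | 4-{2,4-dihydroxy-5-methyl-6-[(4-methylbenzenesulfonyl)oxy]-3-(3-phenylpropanoyl)phenyl}-2,2-dimethyl-4-oxobutanoic acid (keto acid, not isolated) | Cc1c(OS(=O)(=O)c2ccc(C)cc2)c(C(=O)CC(C)(C)C(O)=O)c(O)c(C(=O)CCc3ccccc3)c1O | intermediate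
7 | 8-hydroxy-3,3,7-trimethyl-2,5-dioxo-9-(3-phenylpropanoyl)-2,3,4,5-tetrahydro-1-benzoxepin-6-yl 4-methylbenzenesulfonate (seven-membered lactone) | Cc1c(OS(=O)(=O)c2ccc(C)cc2)c3C(=O)CC(C)(C)C(=O)Oc3c(C(=O)CCc4ccccc4)c1O | intermediate
8 | 3,5-dihydroxy-2-methyl-6-(3-methylbut-2-enoyl)-4-(3-phenylpropanoyl)phenyl 4-methylbenzenesulfonate (enone, not isolated) | Cc1c(OS(=O)(=O)c2ccc(C)cc2)c(C(=O)C=C(C)C)c(O)c(C(=O)CCc3ccccc3)c1O | intermediate
9 | 7-hydroxy-2,2,6-trimethyl-4-oxo-8-(3-phenylpropanoyl)-3,4-dihydro-2H-chromen-5-yl 4-methylbenzenesulfonate | Cc1c(OS(=O)(=O)c2ccc(C)cc2)c3C(=O)CC(C)(C)Oc3c(C(=O)CCc4ccccc4)c1O | intermediate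
10 | (4R)-4,7-dihydroxy-2,2,6-trimethyl-8-(3-phenylpropanoyl)-3,4-dihydro-2H-chromen-5-yl 4-methylbenzenesulfonate | Cc1c(OS(=O)(=O)c2ccc(C)cc2)c3[C@H](O)CC(C)(C)Oc3c(C(=O)CCc4ccccc4)c1O | intermediate
11 | 1-[(4R)-4,5,7-trihydroxy-2,2,6-trimethyl-3,4-dihydro-2H-chromen-8-yl]-3-phenylpropan-1-one | Cc1c(O)c(C(=O)CCc2ccccc2)c2c(c1O)[C@H](O)CC(C)(C)O2 | target

Total step count: 6. Longest linear sequence: 6 steps (1 to 11).

Steps most likely to fail

Step 4 (Proposed new method). The Lewis acid may only chelate the lactone without ionising it, or the acylium ion may be intercepted intermolecularly before it loses CO. Fallback with known chemistry: setting out from 4, tandem Friedel–Crafts acylation and oxa-Michael cyclisation with 3-methylbut-2-enoic acid in MeSO3H/P2O5 at 70 °C should give 9 directly, where the route is rejoined. The tosylate still directs closure onto O-6′. No new compound is made.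

Step 3. C-acylation of a ring deactivated by the ketone and the sulfonate may be sluggish, and the activated acid may close onto the ketone enol (five-membered enol lactone) instead of the phenol. Fallback: setting out from 4, acylation with the more reactive half-ester acid chloride benzyl 4-chloro-2,2-dimethyl-4-oxobutanoate (TiCl4, CH2Cl2, 0 °C; the reagent would be made from 2,2-dimethylsuccinic acid) should give benzyl 4-{2,4-dihydroxy-5-methyl-6-[(4-methylbenzenesulfonyl)oxy]-3-(3-phenylpropanoyl)phenyl}-2,2-dimethyl-4-oxobutanoate F1. Hydrogenolysis (H2, Pd/C, EtOAc) should then release keto acid 6, where the route is rejoined before the lactonisation.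

Step 5. Hydride delivery may be slow or poorly face-selective next to the peri sulfonate, or the 8-acyl ketone may be reduced as well. Fallback: setting out from 9, a Corey–Bakshi–Shibata reduction ((S)-Me-CBS, BH3·SMe2, THF, −20 °C) should give 10, where the route is rejoined. This is a boron-centred, Lewis-acid-activated hydride transfer with a different steric demand. No new compound is made.

Further compounds

F1 | step 3 | benzyl 4-{2,4-dihydroxy-5-methyl-6-[(4-methylbenzenesulfonyl)oxy]-3-(3-phenylpropanoyl)phenyl}-2,2-dimethyl-4-oxobutanoate | Cc1c(OS(=O)(=O)c2ccc(C)cc2)c(C(=O)CC(C)(C)C(=O)OCc4ccccc4)c(O)c(C(=O)CCc3ccccc3)c1O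
F0 | step 4 | none | none
F0 | step 5 | none | none
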